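**Plan**

1. The carbocycle is numbered C1 (bears the coumarin), C2 (=CH), C3 (=O), C4 (C(OH)-prenyl), C5 (CH2), C6 (=O). Its ene-1,4-dione C6(=O)–C1(aryl)=C2H–C3(=O) is the formal adduct of an aldehyde C6–H across an aryl ynone C1≡C2–C3=O, so the C6–C1 bond is cut first, giving an acyclic ynone-aldehyde.
2. Further cuts: coumarin C3–C1 (Sonogashira), C2–C3 (alkynyl Grignard on a lactol), prenyl–C4 (enolate alkylation). The C3–C6 chain with its oxygen pattern is malic acid.
3. Forward: (R)-malic acid → pivalaldehyde acetal → prenylation → hydroxy lactone → TES ether → lactol → ethynyl carbinol → coupling with 3-bromo-7-methoxycoumarin → double oxidation → NHC-catalysed 6-endo-dig ring closure → desilylation. Both coumarin rings come from commercial 7-methoxycoumarin, so the carbocycle is the only ring made.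
4. Stereochemistry: the single stereocentre (C4, R) comes from (R)-malic acid. It is relayed through the tert-butyl acetal centre during prenylation (self-regeneration of stereocentres) and is quaternary, hence fixed, afterwards.
5. Helpers: the pivalaldehyde acetal (lost in step 3), the TES ether on the tertiary alcohol (removed in step 11), the propargylic carbinol (oxidised in step 9).

Key step: step 10

Assumption: (R)-malic acid, pivalaldehyde, prenyl bromide, ethynylmagnesium bromide (THF solution) and 7-methoxycoumarin are taken as commercial; the carbinol carbon of the target is (R).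

Step 1
Reactants: 1 (R)-malic acid; 2 pivalaldehyde
Product: 3 2-[(2R,4R)-2-tert-butyl-5-oxo-1,3-dioxolan-4-yl]acetic acid (cis)
Conditions: t-BuCHO, p-TsOH (cat.), H2SO4 (cat.), pentane, reflux, Dean–Stark; recrystallisation
Reagents that add atoms: pivalaldehyde 2, CC(C)(C)C=O
Why: Acid-catalysed acetalisation of the α-hydroxy acid with azeotropic removal of water should give the 1,3-dioxolan-4-one, the cis isomer (tert-butyl and CH2CO2H on the same face) being thermodynamically preferred and purified by crystallisation, so the new acetal centre is controlled by the malic acid centre.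

Step 2
Reactants: 3; 4 prenyl bromide
Product: 5 2-[(2R,4R)-2-tert-butyl-4-(3-methylbut-2-en-1-yl)-5-oxo-1,3-dioxolan-4-yl]acetic acid
Conditions: LiHMDS (2.2 equiv), THF, −78 °C; prenyl bromide, −78 → −20 °C; aq. HCl work-up
Reagents that add atoms: prenyl bromide 4, CC(C)=CCBr
Why: The carboxylate/lactone-enolate dianion should be alkylated (SN2 at the primary allylic carbon) on the face anti to the tert-butyl group, so prenyl takes the place of the former hydrogen with overall retention (self-regeneration of stereocentres) and the quaternary carbinol centre of the target is set here.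

Step 3
Reactants: 5
Product: 8 (3R)-3-hydroxy-3-(3-methylbut-2-en-1-yl)oxolan-2-one, via mixed isobutyl carbonic anhydride 6 (not isolated), via hydroxyethyl dioxolanone 7 (not isolated)
Conditions: i-BuOCOCl, N-methylmorpholine, THF, −15 °C; NaBH4, THF/H2O, 0 °C; p-TsOH (cat.), CH2Cl2, rt
Reagents that add atoms: none
Why: Mixed-anhydride activation followed by borohydride should reduce only the carboxyl group in the presence of the trisubstituted alkene and the lactone, and the freed primary alcohol should translactonise onto the acylal carbonyl (5-exo-trig) with loss of pivalaldehyde, leaving the quaternary centre untouched.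

Step 4
Reactants: 8
Product: 9 (3R)-3-(3-methylbut-2-en-1-yl)-3-[(triethylsilyl)oxy]oxolan-2-one
Conditions: TESOTf, 2,6-lutidine, CH2Cl2, 0 °C → rt
Reagents that add atoms: triethylsilyl triflate, CC[Si](CC)(CC)OS(=O)(=O)C(F)(F)F
Why: Silyl triflate with a hindered pyridine base silylates tertiary alcohols, and the TES ether should block retro-aldol and β-elimination later while remaining removable under buffered fluoride.

Step 5
Reactants: 9
Product: 10 (3R)-3-(3-methylbut-2-en-1-yl)-3-[(triethylsilyl)oxy]oxolan-2-ol (mixture at C2)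
Conditions: DIBAL-H (1.1 equiv), CH2Cl2, −78 °C; Rochelle salt
Reagents that add atoms: none
Why: Partial lactone reduction should stop at the lactol because the aluminium hemiacetal is stable at −78 °C.

Step 6
Reactants: 10; 11 ethynylmagnesium bromide
Product: 12 (3R,4RS)-3-(3-methylbut-2-en-1-yl)-3-[(triethylsilyl)oxy]hex-5-yne-1,4-diol
Conditions: HC≡CMgBr (3 equiv), THF, 0 °C; aq. NH4Cl
Reagents that add atoms: ethynylmagnesium bromide 11, C#C[Mg]Br
Why: The lactol opens to the magnesium alkoxide of the hydroxy aldehyde, which should take up the alkynyl Grignard reagent (Grignard addition to a lactol); the new secondary carbinol forms as a mixture and is erased by oxidation in step 9.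

Step 7
Reactants: 13 7-methoxycoumarin
Product: 14 3-bromo-7-methoxy-2H-chromen-2-one
Conditions: Br2, NaOAc, AcOH, rt
Reagents that add atoms: bromine, BrBr
Why: The 7-methoxy group (para to C4a) makes C3 of the pyranone the most nucleophilic position, so electrophilic bromination (addition–elimination across C3=C4) should give the 3-bromide.

Step 8
Reactants: 12; 14
Product: 15 3-[(3RS,4R)-3,6-dihydroxy-4-(3-methylbut-2-en-1-yl)-4-[(triethylsilyl)oxy]hex-1-yn-1-yl]-7-methoxy-2H-chromen-2-one
Conditions: PdCl2(PPh3)2 (5 mol %), CuI (10 mol %), Et3N, THF, 45 °C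
Reagents that add atoms: none
Why: Sonogashira coupling should proceed readily because oxidative addition to the electron-poor α-bromo enoate is easy and free hydroxyls and the silyl ether are tolerated.

Step 9
Reactants: 15
Product: 16 3-[(4R)-4-(3-methylbut-2-en-1-yl)-3,6-dioxo-4-[(triethylsilyl)oxy]hex-1-yn-1-yl]-7-methoxy-2H-chromen-2-one (ynone-aldehyde)
Conditions: (COCl)2, DMSO, CH2Cl2, −78 °C; Et3N, −78 → −20 °C
Reagents that add atoms: none
Why: Swern oxidation activates both hydroxyls as alkoxysulfonium ions before base is added, so the 1,4-diol should go to ynone and aldehyde without a lactol-to-lactone detour, and the quaternary C4 cannot epimerise.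

Step 10
Reactants: 16
Product: 17 7-methoxy-3-[(4R)-4-(3-methylbut-2-en-1-yl)-3,6-dioxo-4-[(triethylsilyl)oxy]cyclohex-1-en-1-yl]-2H-chromen-2-one
Conditions: 2-(pentafluorophenyl)-6,7-dihydro-5H-pyrrolo[2,1-c][1,2,4]triazol-2-ium tetrafluoroborate (20 mol %), i-Pr2NEt (20 mol %), toluene (0.02 M), 25–40 °C
Reagents that add atoms: none
Why: Proposed new method: the free triazolylidene adds to the C6 aldehyde to give the enaminol acyl-anion equivalent, whose nucleophilic carbon attacks C1, the β-carbon of the aryl ynone C1≡C2–C3=O, and protonation of the C2 carbanion anti to the new C6–C1 bond followed by loss of the carbene gives the C6 ketone, a redox-neutral alkyne hydroacylation that delivers the ring and the whole ene-1,4-dione at once. The closest known reaction types are the NHC-catalysed intramolecular Stetter reaction of aliphatic aldehydes with enone acceptors and the NHC-catalysed intramolecular hydroacylation of alkynes, and 6-endo-dig additions of O- and N-nucleophiles to ynones whose carbonyl lies in the new ring (flavones, dihydropyranones, 4-quinolones) show that this closure is geometrically accessible; new is an acyl-anion equivalent closing a carbocycle endo onto an ynone, which must follow the stepwise polar anti pathway because the ring can only hold a cis C1=C2 bond. The one ring closed is the six-membered carbocycle, mode 6-endo-dig, with both alkyne carbons ending inside the ring. No new stereocentre is formed, and the C4 centre is quaternary, cannot enolise and is carried through unchanged. The selectivity needed is attack at C1 and not at C2 (5-exo-dig) or at the C3 carbonyl (four-membered benzoin): ynone polarisation makes C1 the only electrophilic alkyne carbon and the short tether excludes 1,2-addition, while high dilution should suppress intermolecular benzoin and Stetter reactions and the poor leaving-group ability of the silyloxy group should prevent β-elimination towards the quinone.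

Step 11
Reactants: 17
Product: 18 7-methoxy-3-[(4R)-4-hydroxy-4-(3-methylbut-2-en-1-yl)-3,6-dioxocyclohex-1-en-1-yl]-2H-chromen-2-one (target)
Conditions: HF·pyridine, pyridine, THF, 0 °C → rt
Reagents that add atoms: none
Why: Pyridine-buffered HF·pyridine should cleave the tertiary Si–O bond under near-neutral conditions, avoiding E1cB loss of water from the β-hydroxy ketone to the quinone, and the quaternary centre cannot change configuration.

**Compound list**

1 | (R)-malic acid | O[C@H](CC(=O)O)C(=O)O | starting material
2 | pivalaldehyde | CC(C)(C)C=O | starting material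
3 | 2-[(2R,4R)-2-tert-butyl-5-oxo-1,3-dioxolan-4-yl]acetic acid | OC(=O)C[C@H]1O[C@@H](C(C)(C)C)OC1=O | intermediate
4 | prenyl bromide (1-bromo-3-methylbut-2-ene) | CC(C)=CCBr | starting material
5 | 2-[(2R,4R)-2-tert-butyl-4-(3-methylbut-2-en-1-yl)-5-oxo-1,3-dioxolan-4-yl]acetic acid | OC(=O)C[C@@]1(CC=C(C)C)O[C@@H](C(C)(C)C)OC1=O | intermediate
6 | 2-[(2R,4R)-2-tert-butyl-4-(3-methylbut-2-en-1-yl)-5-oxo-1,3-dioxolan-4-yl]acetic isobutyl carbonic anhydride | CC(C)COC(=O)OC(=O)C[C@@]1(CC=C(C)C)O[C@@H](C(C)(C)C)OC1=O | intermediate (not isolated)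
7 | (2R,5R)-2-tert-butyl-5-(2-hydroxyethyl)-5-(3-methylbut-2-en-1-yl)-1,3-dioxolan-4-one | OCC[C@@]1(CC=C(C)C)O[C@@H](C(C)(C)C)OC1=O | intermediate (not isolated)
8 | (3R)-3-hydroxy-3-(3-methylbut-2-en-1-yl)oxolan-2-one | O=C1OCC[C@]1(O)CC=C(C)C | intermediate
9 | (3R)-3-(3-methylbut-2-en-1-yl)-3-[(triethylsilyl)oxy]oxolan-2-one | O=C1OCC[C@]1(O[Si](CC)(CC)CC)CC=C(C)C | intermediate
10 | (3R)-3-(3-methylbut-2-en-1-yl)-3-[(triethylsilyl)oxy]oxolan-2-ol (mixture at C2) | OC1OCC[C@]1(O[Si](CC)(CC)CC)CC=C(C)C | intermediate
11 | ethynylmagnesium bromide | C#C[Mg]Br | starting material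
12 | (3R,4RS)-3-(3-methylbut-2-en-1-yl)-3-[(triethylsilyl)oxy]hex-5-yne-1,4-diol | C#CC(O)[C@@](O[Si](CC)(CC)CC)(CC=C(C)C)CCO | intermediate
13 | 7-methoxycoumarin (7-methoxy-2H-chromen-2-one) | COc1ccc2ccc(=O)oc2c1 | starting material
14 | 3-bromo-7-methoxy-2H-chromen-2-one | COc1ccc2cc(Br)c(=O)oc2c1 | intermediate
15 | 3-[(3RS,4R)-3,6-dihydroxy-4-(3-methylbut-2-en-1-yl)-4-[(triethylsilyl)oxy]hex-1-yn-1-yl]-7-methoxy-2H-chromen-2-one | COc1ccc2cc(C#CC(O)[C@@](O[Si](CC)(CC)CC)(CC=C(C)C)CCO)c(=O)oc2c1 | intermediate
16 | 3-[(4R)-4-(3-methylbut-2-en-1-yl)-3,6-dioxo-4-[(triethylsilyl)oxy]hex-1-yn-1-yl]-7-methoxy-2H-chromen-2-one | COc1ccc2cc(C#CC(=O)[C@@](O[Si](CC)(CC)CC)(CC=C(C)C)CC=O)c(=O)oc2c1 | intermediate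
17 | 7-methoxy-3-[(4R)-4-(3-methylbut-2-en-1-yl)-3,6-dioxo-4-[(triethylsilyl)oxy]cyclohex-1-en-1-yl]-2H-chromen-2-one | COc1ccc2cc(C3=CC(=O)[C@@](O[Si](CC)(CC)CC)(CC=C(C)C)CC3=O)c(=O)oc2c1 | intermediate
18 | 7-methoxy-3-[(4R)-4-hydroxy-4-(3-methylbut-2-en-1-yl)-3,6-dioxocyclohex-1-en-1-yl]-2H-chromen-2-one | COc1ccc2cc(C3=CC(=O)[C@@](O)(CC=C(C)C)CC3=O)c(=O)oc2c1 | target

**Step count and risks**

Total steps: 11. Longest linear sequence: 10 (steps 1–6 and 8–11, from (R)-malic acid).

Steps most likely to fail:

1. Step 10 (proposed new method). The enaminol may not close in the 6-endo-dig sense; the carbene may instead be consumed by conjugate addition to the ynone, or intermolecular benzoin and aldol processes may take over. The fallback uses known chemistry and sets out from 16. Hydroiodination (NaI, AcOH, rt, anti addition) should give the (Z)-β-iodo enone F1, with iodine cis to the C3 carbonyl. Intramolecular Nozaki–Hiyama–Kishi reaction (CrCl2, NiCl2 cat., DMF) should close the six-membered ring to the cyclic allylic alcohol F2 (mixture at C6). Dess–Martin oxidation of F2 should return to the route at 17.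

2. Step 6. Addition to the neopentyl-type aldehyde released from the lactol may be sluggish, and the magnesium alkoxide next to the tertiary silyl ether may trigger silyl migration. The fallback brings C3 in at the acid oxidation level and the coumarin as the nucleophile; it sets out from 9 and 14. Sonogashira coupling of 14 with trimethylsilylacetylene should give the silyl alkyne F3, and K2CO3 (cat.)/MeOH should give 3-ethynyl-7-methoxycoumarin F4. The lithium acetylide of F4 (LiHMDS, THF, −78 °C) is added to lactone 9 with BF3·OEt2 to give the hydroxy ynone F5 (open form or hemiketal). Dess–Martin oxidation of F5 should return to the route at 16, bypassing steps 5, 6, 8 and 9.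

3. Step 3. Chemoselectivity may be lost by over-reduction of the acylal lactone or of the newly formed hydroxy lactone. The fallback reduces before the alkene is present and alkylates a monoanion; it sets out from 3. BH3·SMe2 should reduce the carboxyl group to the hydroxyethyl dioxolanone F6, which is silylated at once (TBSCl, imidazole) to the silyl ether F7. LDA then prenyl bromide 4 (attack anti to tert-butyl) should give the prenylated dioxolanone F8. Aqueous HF in MeCN should remove the silyl group and induce translactonisation with loss of pivalaldehyde, returning to the route at 8.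

**Further compounds**

F1 | step 10 | 3-[(1Z,4R)-1-iodo-4-(3-methylbut-2-en-1-yl)-3,6-dioxo-4-[(triethylsilyl)oxy]hex-1-en-1-yl]-7-methoxy-2H-chromen-2-one | COc1ccc2cc(/C(I)=C/C(=O)[C@@](O[Si](CC)(CC)CC)(CC=C(C)C)CC=O)c(=O)oc2c1
F2 | step 10 | 3-[(4R,6RS)-6-hydroxy-4-(3-methylbut-2-en-1-yl)-3-oxo-4-[(triethylsilyl)oxy]cyclohex-1-en-1-yl]-7-methoxy-2H-chromen-2-one | COc1ccc2cc(C3=CC(=O)[C@@](O[Si](CC)(CC)CC)(CC=C(C)C)CC3O)c(=O)oc2c1
F3 | step 6 | 7-methoxy-3-[(trimethylsilyl)ethynyl]-2H-chromen-2-one | COc1ccc2cc(C#C[Si](C)(C)C)c(=O)oc2c1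
F4 | step 6 | 3-ethynyl-7-methoxy-2H-chromen-2-one | COc1ccc2cc(C#C)c(=O)oc2c1
F5 | step 6 | 3-[(4R)-6-hydroxy-4-(3-methylbut-2-en-1-yl)-3-oxo-4-[(triethylsilyl)oxy]hex-1-yn-1-yl]-7-methoxy-2H-chromen-2-one | COc1ccc2cc(C#CC(=O)[C@@](O[Si](CC)(CC)CC)(CC=C(C)C)CCO)c(=O)oc2c1
F6 | step 3 | (2R,5R)-2-tert-butyl-5-(2-hydroxyethyl)-1,3-dioxolan-4-one | OCC[C@H]1O[C@@H](C(C)(C)C)OC1=O
F7 | step 3 | (2R,5R)-2-tert-butyl-5-[2-[(tert-butyldimethylsilyl)oxy]ethyl]-1,3-dioxolan-4-one | CC(C)(C)[Si](C)(C)OCC[C@H]1O[C@@H](C(C)(C)C)OC1=O
F8 | step 3 | (2R,5R)-2-tert-butyl-5-[2-[(tert-butyldimethylsilyl)oxy]ethyl]-5-(3-methylbut-2-en-1-yl)-1,3-dioxolan-4-one | CC(C)(C)[Si](C)(C)OCC[C@@]1(CC=C(C)C)O[C@@H](C(C)(C)C)OC1=O
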